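Atoms carry prostaglandin numbering throughout: C1 is the carboxyl carbon, the ring is C8–C12 (C9 carbonyl, C11 carbinol), C15 is the side-chain carbinol and C20 the terminal methyl.

Assumption: (S)-oct-1-en-3-ol (5) is treated as a catalogue compound of high enantiomeric purity; C15 is never touched, so its purity is carried unchanged into 14.

## The problem

13,14-Dihydro-PGE1 (14) is a cyclopentanone with the ketone at C9, a hydroxyl at C11, a saturated seven-carbon acid chain on C8 and a saturated (S)-3-hydroxyoctyl chain on C12. Four stereocenters must be delivered as 8R, 11R, 12R, 15S: the three ring centres are contiguous and all-trans, and C15 lies three bonds out from the ring. Within the ring, C11 can control C12, because a reagent adds to a 4-oxygenated cyclopentenone anti to the oxygen. C12 in turn controls C8 thermodynamically, because C8 is alpha to the ketone and the 2,3-trans arrangement is the stable one. C15 is too remote for ring control and must come in with a chiral building block. The β-hydroxy ketone is the fragile element: base or strong acid dehydrates it to the cyclopentenone and epimerises C8, so the ketol must be unveiled late under buffered conditions and the ester hydrolysed enzymatically. The target contains no alkene, so any olefin used to make a carbon–carbon bond can be hydrogenated away and its geometry does not matter, which suits olefin metathesis. Two features make the key step possible: C7 and C13 are the first chain atoms on the adjacent ring carbons C8 and C12, so they can be tied together as a C7=C13 cyclobutene fused across C8–C12, and O11 and O15 are 1,5-related, so one silicon atom can bridge them and hold the ω-chain alkene next to C13 (eight-membered ring Si, O11, C11, C12, C13, C14, C15, O15).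

## Retrosynthesis

**Ester and C8 configuration (14 ⇒ 13 ⇒ 12).** No skeletal bond is cut. The acid 14 is drawn as its methyl ester 13, and 13 as its C8 epimer 12, in which the two chains are cis. This is preferred to building the trans relationship kinetically, because a ring fused across C8–C12 necessarily delivers the cis isomer and the trans isomer is the thermodynamic one. Forward, this asks for a base mild enough to equilibrate C8 without dehydrating the ketol, and for ester cleavage at neutral pH.

**Silicon bridge and the two alkenes (12 ⇒ 11 ⇒ 10).** The O11–Si and O15–Si bonds are restored, giving silaketal 11, and the C6–C7 and C13–C14 single bonds are redrawn as double bonds, giving diene 10. The bridge is preferred to two separate protecting groups because it doubles as the tether of the key step. The alkenes cost only one hydrogenation, since the target is saturated. Forward, the hydrogenation must not move either double bond toward C12 or C15, and the silicon must come off under acidic fluoride conditions that the ketol tolerates.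

**Key disconnection (10 ⇒ 8 + 9).** C6=C7 and C13=C14 are cut and C7 is rejoined to C13, which gives the cis-fused cyclobutene 8 carrying the octenyl unit on O11 through silicon, and the ester olefin 9. The neighbouring cuts are C12–C13 (conjugate addition of an ω-chain nucleophile) and C7–C8 (alkylation of the resulting enolate). For this target they would need an sp3 organometallic carrying a protected carbinol, and an enolate alkylation that competes with proton exchange and loss of O11. Cutting one bond further out in each chain turns both fragments into simple terminal alkenes and lets ring strain drive the reaction. Compound 10 has 27 carbons and two chains; 8 is a small bicycle assembled from three commercial pieces and 9 is commercial. The forward reaction must open the cyclobutene, close the eight-membered ring at C13 only, and extend C7 by cross-metathesis, without oligomerisation.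

**Tether assembly (8 ⇒ 4 + 5 + 6).** The two Si–O bonds are cut, giving ketol 4, allylic alcohol 5 and dichlorosilane 6; the monochloride 7 is the intermediate. This is the only place where C15 enters, as a purchased stereocenter. The forward reaction must give the unsymmetrical silaketal rather than the two symmetrical ones, under a base too weak to dehydrate 4.

**Cyclobutene (4 ⇒ 3 ⇒ 1 + 2).** The silyl ether 3 is the protected form of 4, and its C7–C8 and C12–C13 bonds are cut in a [2+2] sense to enone 1 and alkyne 2. The bulky silyl ether on 1 is kept for the photochemical step because it directs the alkyne to the face anti to O11. Attaching the tether first would place a second alkene in reach of the excited enone. The forward reaction must set C12 anti to O11; C8 follows from the cis ring fusion.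

## Roads not taken

**Alternative 1: amino-acid-catalysed dimerisation of a C4 dialdehyde.**
- Cut: the ring at C8–C9 and C11=C12, and a lactol bond O9–C6.
- Forward key step: two molecules of succinaldehyde A1 are joined by an enamine aldol, hemiacetalisation and an intramolecular aldol condensation to the bicyclic enal A2, (3aR,6aS)-2-hydroxy-3,3a,6,6a-tetrahydro-2H-cyclopenta[b]furan-5-carbaldehyde.
- Merits: C8 and C9 are set by a catalyst from an achiral feedstock, there is no photochemistry, and later conjugate addition to C12 gives the C8/C12 trans relationship directly, with no equilibration.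
- Weak points for this target:
  - A2 has the F-series oxidation pattern. O9 is an alcohol-level oxygen, and C11 is an enal carbon carrying a formyl carbon that is not in the target.
  - Reaching 14 would need acetal formation, conjugate addition of an sp3 organocopper reagent carrying C13–C20 (itself made in several steps from a chiral alcohol), ozonolytic removal of the formyl carbon, stereoselective reduction at C11, protection of O11, lactol olefination with a C1–C5 ylide, hydrogenation, oxidation at C9 and deprotection. On paper this is about ten operations plus fragment preparation.
  - Dimerisation of A1 competes with its oligomerisation, so throughput of the first step is inherently modest.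
- Comparison: this road is better in catalytic enantiocontrol and in setting C8 correctly from the start. The chosen plan offers redox economy instead: the C9 ketone and O11 are at their final oxidation level from compound 1 onward, there is no O9/O11 differentiation, and both chains arrive in one operation from commercial alkenes. It pays with a photochemical step and a C8 equilibration.

**Alternative 2: mixed Kolbe electrolysis with radical cyclisation.**
- Cut: C7–C8 and C12–C13, homolytically.
- Forward key step: co-electrolysis of the acetal acid A3, 3-ethoxy-3-{[(1S,4R)-4-(tert-butyldimethylsilyloxy)cyclopent-2-en-1-yl]oxy}propanoic acid, with the chain acid A4, (S)-4-(tert-butyldimethylsilyloxy)nonanoic acid, at a platinum anode. The C7 radical from A3 closes onto C8 (oxolane ring), and the resulting C12 radical couples with the C13 radical from A4 to give the cis-fused oxabicycle A5.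
- Merits: two C–C bonds and a ring form without any metal reagent. The C12–C13 bond is made sp3–sp3, so the ω chain arrives saturated as the target requires. The cis-fused ring places C7 on the α face and coupling at C12 occurs anti to it, so C8/C12 are trans without equilibration.
- Weak points for this target:
  - Radical cross-coupling is statistical: the C12 radical must meet the radical from A4 rather than its own kind, which needs a large excess of A4 and still gives symmetrical dimers and disproportionation products.
  - Selectivity at C12 rests only on the shape of the bicyclic radical.
  - A3 and A4 each need several preparative steps.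
  - A5 is at the wrong oxidation level at C6 (acetal) and C9 (ether). Acetal hydrolysis, olefination with C1–C5, hydrogenation, oxidation at C9 and desilylation would still follow.
- Comparison: this road is better in avoiding noble metals, in making C12–C13 saturated directly and in setting C8. The chosen plan offers tether-controlled rather than statistical bond formation, commercial chain fragments, and a shorter path after the key step.

**Alternative 3: Piancatelli rearrangement of a 2,5-disubstituted furan.**
- Cut: the ring bond C8–C12.
- Forward key step: aqueous ZnCl2 ionises the furyl carbinol A6, methyl 7-{5-[(3S)-3-(tert-butyldimethylsilyloxy)octyl]furan-2-yl}-7-hydroxyheptanoate. Water adds at the furan carbon bearing the ω chain, the ring opens, and conrotatory 4π closure of the hydroxypentadienyl cation gives the 4-hydroxycyclopent-2-enone A7.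
- Merits: inexpensive aromatic starting materials, all twenty carbons in place before the ring forms, and the carbocycle made in one step with defined relative configuration.
- Weak points for this target:
  - The hydroxyl of A7 sits on C12 as a tertiary alcohol geminal to the ω chain, and C11 is an unoxygenated alkene carbon; the target needs H on C12 and OH on C11.
  - Correcting this would need isomerisation to a 2,3-dialkyl-4-hydroxycyclopent-2-enone and then reduction of a tetrasubstituted enone with C8 and C12 trans to each other, whereas hydrogenation delivers cis.
  - The relative configuration formed (ω chain cis to the α chain) is not that of the target.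
  - The remote C15 centre cannot bias the electrocyclisation, so both ring enantiomers form and half the material is a diastereomer with the wrong ring.
- Comparison: this road is cheaper and equally convergent up to the ring. The chosen plan takes the absolute ring configuration from compound 1 and has oxygen on the correct carbon from the start; in exchange it needs a purchased chiral enone and a ruthenium catalyst.

Key step: step 4

## Route

Step 1
Reactants: 1 (R)-4-(tert-butyldimethylsilyloxy)cyclopent-2-en-1-one; 2 acetylene
Product: 3 (1S,4R,5R)-4-(tert-butyldimethylsilyloxy)bicyclo[3.2.0]hept-6-en-2-one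
Conditions: C2H2 (sat.), CH2Cl2, hν (medium-pressure Hg lamp, uranium-glass filter, λ > 340 nm), −78 °C, to partial conversion
Reagents that add atoms: none
Why: Enone–alkyne [2+2] photocycloaddition across C8=C12; the four/five ring fusion can only be cis and the bulky silyloxy group on C11 should direct the alkyne to the opposite face, which sets C12 (R, C13 trans to O11) and, provisionally, C8 (S); the long-wavelength cut-off and partial conversion limit secondary 1,3-acyl shift of the β,γ-unsaturated ketone product, and the minor syn adduct is a separable diastereomer.

Step 2
Reactants: 3 (1S,4R,5R)-4-(tert-butyldimethylsilyloxy)bicyclo[3.2.0]hept-6-en-2-one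
Product: 4 (1S,4R,5R)-4-hydroxybicyclo[3.2.0]hept-6-en-2-one
Conditions: HF·pyridine, pyridine, THF, 0 °C → rt
Reagents that add atoms: none
Why: Acidic fluoride cleavage of a secondary silyl ether; the buffered reagent avoids the basic conditions under which the β-silyloxy ketone would eliminate (E1cB), and no stereocenter is touched.

Step 3
Reactants: 4 (1S,4R,5R)-4-hydroxybicyclo[3.2.0]hept-6-en-2-one; 5 (S)-oct-1-en-3-ol; 6 dichlorodiisopropylsilane
Product: 8 (1S,4R,5R)-4-({diisopropyl[(3S)-oct-1-en-3-yloxy]silyl}oxy)bicyclo[3.2.0]hept-6-en-2-one, via chloro(diisopropyl)[(3S)-oct-1-en-3-yloxy]silane 7 (not isolated)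
Conditions: 5 (1.2 equiv) added slowly to 6 (1.2 equiv), imidazole, CH2Cl2, 0 °C; then 4 (1.0 equiv), imidazole, rt
Reagents that add atoms: none
Why: Stepwise O-silylation to an unsymmetrical silaketal: the first chloride of 6 is displaced by 5 at 0 °C and the more hindered Si–Cl of 7 reacts only when 4 is added; imidazole is too weak a base to dehydrate the ketol, and only O–Si bonds form, so C11 and C15 keep their configuration.

Step 4
Reactants: 8 (1S,4R,5R)-4-({diisopropyl[(3S)-oct-1-en-3-yloxy]silyl}oxy)bicyclo[3.2.0]hept-6-en-2-one; 9 methyl hept-6-enoate
Product: 10 methyl (6E,8S,11R,12R,13Z,15S)-11,15-[(diisopropylsilanediyl)bis(oxy)]-9-oxoprosta-6,13-dien-1-oate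
Conditions: second-generation Hoveyda–Grubbs catalyst RuCl2(=CH-C6H4-2-OiPr)(H2IMes) (5–10 mol %; H2IMes = 1,3-dimesityl-4,5-dihydroimidazol-2-ylidene), 9 (5 equiv), CH2Cl2 (5 mM in 8), 40 °C, argon sweep
Reagents that add atoms: none
Why: Domino ring-opening/ring-closing/cross-metathesis; the catalyst is loaded first by the unhindered olefin 9, the resulting ruthenium alkylidene undergoes [2+2] cycloaddition to the strained C7=C13 bond of 8 on its convex face, and cycloreversion of the metallacyclobutane opens the four-membered ring irreversibly, leaving the ester chain on one former cyclobutene carbon and ruthenium on the other. When ruthenium sits on C13 it is held next to the tethered C14=CH2 unit and a second metallacyclobutane closes the eight-membered 1,3-dioxa-2-silacyclooct-5-ene by ring-closing metathesis (endocyclic C13=C14 necessarily Z, ring trans-fused across C11–C12); when ruthenium sits on C7 it is capped by cross-metathesis with 9 and C13 is closed afterwards by secondary metathesis with the tethered vinyl group, so both modes of opening converge on 10. The closest known reaction types are ring-rearrangement metathesis of cyclobutenes bearing a pendant alkene, temporary silicon-tethered ring-closing metathesis of allylic/homoallylic silaketals to eight-membered rings, and ring-opening cross-metathesis of bicyclo[3.2.0]heptenes. No stereocenter is created: C8, C11, C12 and C15 are carried over, and the one undefined element, the C6=C7 geometry (mainly E expected), disappears in step 5. The step needs site selectivity (ring closure at C13, chain extension at C7) and chemoselectivity against ring-opening oligomerisation. The first is secured by the tether, since O11 and C7 lie on opposite faces of the cyclopentanone in a 1,3-relationship and could only be joined through a prohibitively strained bridged nine-membered ring; the second by high dilution in 8, the excess of 9 and removal of ethene.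

Step 5
Reactants: 10 methyl (6E,8S,11R,12R,13Z,15S)-11,15-[(diisopropylsilanediyl)bis(oxy)]-9-oxoprosta-6,13-dien-1-oate
Product: 11 methyl (8S,11R,12R,15S)-11,15-[(diisopropylsilanediyl)bis(oxy)]-9-oxoprostan-1-oate
Conditions: H2 (1 atm), 5% Pt/C, EtOAc, rt
Reagents that add atoms: none
Why: Heterogeneous catalytic hydrogenation of two 1,2-disubstituted alkenes; platinum is chosen over palladium because it causes far less double-bond migration (which would endanger C12 and C15) and less allylic C–O hydrogenolysis at C15, while the ketone and silaketal are inert under neutral conditions at 1 atm.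

Step 6
Reactants: 11 methyl (8S,11R,12R,15S)-11,15-[(diisopropylsilanediyl)bis(oxy)]-9-oxoprostan-1-oate
Product: 12 methyl 7-[(1S,2R,3R)-3-hydroxy-2-[(3S)-3-hydroxyoctyl]-5-oxocyclopentyl]heptanoate
Conditions: HF·pyridine, pyridine, MeCN, 0 °C
Reagents that add atoms: none
Why: Fluoride cleavage of both Si–O bonds under buffered acidic conditions of the kind used to unmask β-hydroxy cyclopentanones of the E series without dehydration; no C–O bond or stereocenter is affected.

Step 7
Reactants: 12 methyl 7-[(1S,2R,3R)-3-hydroxy-2-[(3S)-3-hydroxyoctyl]-5-oxocyclopentyl]heptanoate
Product: 13 methyl 7-[(1R,2R,3R)-3-hydroxy-2-[(3S)-3-hydroxyoctyl]-5-oxocyclopentyl]heptanoate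
Conditions: KOAc, MeOH, rt; recovered 12 recycled
Reagents that add atoms: none
Why: Thermodynamic epimerisation of the α-stereocenter through the enol: C8 is the only enolisable stereocenter, and in 2,3-dialkylcyclopentanones the trans isomer is favoured, so C12 (R) sets C8 (R); acetate is a weak enough base that β-elimination of the C11 hydroxyl should stay slow.

Step 8
Reactants: 13 methyl 7-[(1R,2R,3R)-3-hydroxy-2-[(3S)-3-hydroxyoctyl]-5-oxocyclopentyl]heptanoate
Product: 14 7-[(1R,2R,3R)-3-hydroxy-2-[(3S)-3-hydroxyoctyl]-5-oxocyclopentyl]heptanoic acid (13,14-dihydro-PGE1)
Conditions: porcine liver esterase, pH 7.5 phosphate buffer/acetone, 30 °C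
Reagents that add atoms: water, O
Why: Enzymatic ester hydrolysis at neutral pH, the established way to free E-series acids from their methyl esters without dehydration or C8 epimerisation; no stereocenter is involved.

## Compound list

1 | (R)-4-(tert-butyldimethylsilyloxy)cyclopent-2-en-1-one | O=C1C=C[C@H](O[Si](C)(C)C(C)(C)C)C1 | starting material
2 | acetylene (ethyne) | C#C | starting material
3 | (1S,4R,5R)-4-(tert-butyldimethylsilyloxy)bicyclo[3.2.0]hept-6-en-2-one (cis-fused, cyclobutene anti to O11) | CC(C)(C)[Si](C)(C)O[C@@H]1CC(=O)[C@H]2C=C[C@@H]12 | intermediate
4 | (1S,4R,5R)-4-hydroxybicyclo[3.2.0]hept-6-en-2-one | O[C@@H]1CC(=O)[C@H]2C=C[C@@H]12 | intermediate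
5 | (S)-oct-1-en-3-ol | CCCCC[C@H](O)C=C | starting material
6 | dichlorodiisopropylsilane | CC(C)[Si](Cl)(Cl)C(C)C | starting material
7 | chloro(diisopropyl)[(3S)-oct-1-en-3-yloxy]silane | CCCCC[C@H](O[Si](Cl)(C(C)C)C(C)C)C=C | intermediate (not isolated)
8 | (1S,4R,5R)-4-({diisopropyl[(3S)-oct-1-en-3-yloxy]silyl}oxy)bicyclo[3.2.0]hept-6-en-2-one | C=C[C@H](CCCCC)O[Si](C(C)C)(C(C)C)O[C@@H]1CC(=O)[C@H]2C=C[C@@H]12 | intermediate
9 | methyl hept-6-enoate | C=CCCCCC(=O)OC | starting material
10 | methyl (6E,8S,11R,12R,13Z,15S)-11,15-[(diisopropylsilanediyl)bis(oxy)]-9-oxoprosta-6,13-dien-1-oate (cyclopentanone with cis C8/C12 chains; O11 and O15 bridged by iPr2Si in an eight-membered ring trans-fused at C11–C12) | COC(=O)CCCC/C=C/[C@@H]1C(=O)C[C@H]2O[Si](C(C)C)(C(C)C)O[C@@H](CCCCC)/C=C\[C@H]12 | intermediate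
11 | methyl (8S,11R,12R,15S)-11,15-[(diisopropylsilanediyl)bis(oxy)]-9-oxoprostan-1-oate | COC(=O)CCCCCC[C@@H]1C(=O)C[C@H]2O[Si](C(C)C)(C(C)C)O[C@@H](CCCCC)CC[C@H]12 | intermediate
12 | methyl 7-[(1S,2R,3R)-3-hydroxy-2-[(3S)-3-hydroxyoctyl]-5-oxocyclopentyl]heptanoate (C8 epimer of 13) | CCCCC[C@H](O)CC[C@H]1[C@H](O)CC(=O)[C@H]1CCCCCCC(=O)OC | intermediate
13 | methyl 7-[(1R,2R,3R)-3-hydroxy-2-[(3S)-3-hydroxyoctyl]-5-oxocyclopentyl]heptanoate | CCCCC[C@H](O)CC[C@H]1[C@H](O)CC(=O)[C@@H]1CCCCCCC(=O)OC | intermediate
14 | 7-[(1R,2R,3R)-3-hydroxy-2-[(3S)-3-hydroxyoctyl]-5-oxocyclopentyl]heptanoic acid (13,14-dihydro-PGE1) | CCCCC[C@H](O)CC[C@H]1[C@H](O)CC(=O)[C@@H]1CCCCCCC(=O)O | target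

## Step count and risk

Total step count: 8. Longest linear sequence: 8 steps (1 → 14); compounds 2, 5, 6 and 9 are commercial and enter without prior steps.

**Step 4 (key step).** Ring-opening oligomerisation of the cyclobutene, or capping of both termini by 9, may outrun closure of the trans-fused eight-membered ring. Chelation of the C9 carbonyl oxygen to the C7 alkylidene may also slow turnover. The fallback separates the three metathesis events into known operations. Starting from 8, ring-opening with ethene (1 atm, same catalyst) gives (2S,3R,4R)-2,3-diethenyl-4-({diisopropyl[(3S)-oct-1-en-3-yloxy]silyl}oxy)cyclopentan-1-one F1. F1 is then cyclised at high dilution under argon by ordinary silicon-tethered ring-closing metathesis, in which only the C13 vinyl group can reach the tether, to the ring-rearranged C8-vinyl silaketal F2 (compound 10 with a vinyl group in place of the heptenoate chain). Cross-metathesis of F2 with an excess of 9 returns to the route at 10.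

**Step 1.** Secondary photoisomerisation of the β,γ-unsaturated ketone product (1,3-acyl shift) and slow conversion with gaseous acetylene may erode the yield; facial selectivity depends only on the silyl ether. The fallback uses a two-step acetylene surrogate. Starting from 1, [2+2] photocycloaddition with (Z)-1,2-dichloroethene gives (1S,4R,5R)-4-(tert-butyldimethylsilyloxy)-6,7-dichlorobicyclo[3.2.0]heptan-2-one F3 (mixture at the two chlorine-bearing carbons). F3 has no β,γ-enone chromophore and can be irradiated to full conversion. Reductive 1,2-elimination with activated zinc dust in warm ethanol then returns to the route at 3.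

**Step 3.** Double substitution at silicon may scramble the product into the two symmetrical silaketals, and the ketol 4 may dehydrate under base. The fallback uses a monochlorosilane, which cannot over-react. Starting from 5, chlorodiisopropylsilane and imidazole give diisopropyl[(3S)-oct-1-en-3-yloxy]silane F4. N-Bromosuccinimide in CH2Cl2 at 0 °C converts the Si–H bond into bromo(diisopropyl)[(3S)-oct-1-en-3-yloxy]silane F5, which is treated in the same flask with 4 and imidazole and returns to the route at 8.

**Step 5.** Metal-mediated migration of C13=C14 toward C12 or C15 before saturation would scramble those centres; hydrogenolysis of the allylic C15–O bond and slow reduction of the ketone are further risks. The fallback is metal-free diimide reduction (2-nitrobenzenesulfonohydrazide, Et3N, CH2Cl2, rt). It transfers H2 in a concerted syn fashion and can neither isomerise alkenes nor cleave C–O bonds. It sets out from 10 and arrives directly at 11 with no new compound (F0).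

**Step 7.** Equilibration may be incomplete, and β-elimination of the free C11 hydroxyl to the cyclopentenone may compete. The fallback corrects C8 before the ketol is unveiled. Starting from 11, triethylamine in CH2Cl2 at rt equilibrates the silaketal, which has no free hydroxyl and whose epimers differ more in shape, to methyl (8R,11R,12R,15S)-11,15-[(diisopropylsilanediyl)bis(oxy)]-9-oxoprostan-1-oate F6. Cleavage of the silicon bridge with HF·pyridine as in step 6 then returns to the route at 13.

## Further compounds

F1 | step 4 | (2S,3R,4R)-2,3-diethenyl-4-({diisopropyl[(3S)-oct-1-en-3-yloxy]silyl}oxy)cyclopentan-1-one | C=C[C@H](CCCCC)O[Si](C(C)C)(C(C)C)O[C@@H]1CC(=O)[C@@H](C=C)[C@H]1C=C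
F2 | step 4 | ring-rearranged C8-vinyl silaketal (compound 10 with CH=CH2 on C8 in place of the heptenoate chain) | C=C[C@@H]1C(=O)C[C@H]2O[Si](C(C)C)(C(C)C)O[C@@H](CCCCC)/C=C\[C@H]12
F3 | step 1 | (1S,4R,5R)-4-(tert-butyldimethylsilyloxy)-6,7-dichlorobicyclo[3.2.0]heptan-2-one (mixture at C6 and C7 of the bicycle) | CC(C)(C)[Si](C)(C)O[C@@H]1CC(=O)[C@H]2C(Cl)C(Cl)[C@@H]12
F4 | step 3 | diisopropyl[(3S)-oct-1-en-3-yloxy]silane | CCCCC[C@H](O[SiH](C(C)C)C(C)C)C=C
F5 | step 3 | bromo(diisopropyl)[(3S)-oct-1-en-3-yloxy]silane | CCCCC[C@H](O[Si](Br)(C(C)C)C(C)C)C=C
F0 | step 5 | none | none
F6 | step 7 | methyl (8R,11R,12R,15S)-11,15-[(diisopropylsilanediyl)bis(oxy)]-9-oxoprostan-1-oate | COC(=O)CCCCCC[C@H]1C(=O)C[C@H]2O[Si](C(C)C)(C(C)C)O[C@@H](CCCCC)CC[C@H]12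
A1 | alternative 1 | succinaldehyde (butanedial) | O=CCCC=O
A2 | alternative 1 | (3aR,6aS)-2-hydroxy-3,3a,6,6a-tetrahydro-2H-cyclopenta[b]furan-5-carbaldehyde | O=CC1=C[C@H]2CC(O)O[C@H]2C1
A3 | alternative 2 | 3-ethoxy-3-{[(1S,4R)-4-(tert-butyldimethylsilyloxy)cyclopent-2-en-1-yl]oxy}propanoic acid (acetal carbon undefined) | CCOC(CC(=O)O)O[C@@H]1C=C[C@H](O[Si](C)(C)C(C)(C)C)C1
A4 | alternative 2 | (S)-4-(tert-butyldimethylsilyloxy)nonanoic acid | CCCCC[C@H](O[Si](C)(C)C(C)(C)C)CCC(=O)O
A5 | alternative 2 | cis-fused 3-ethoxy-2-oxabicyclo[3.3.0]octane carrying the C11 silyl ether and the protected ω chain on C12 (acetal carbon undefined) | CCCCC[C@H](O[Si](C)(C)C(C)(C)C)CC[C@H]1[C@H](O[Si](C)(C)C(C)(C)C)C[C@@H]2OC(OCC)C[C@H]12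
A6 | alternative 3 | methyl 7-{5-[(3S)-3-(tert-butyldimethylsilyloxy)octyl]furan-2-yl}-7-hydroxyheptanoate (carbinol carbon undefined) | COC(=O)CCCCCC(O)c1ccc(CC[C@@H](O[Si](C)(C)C(C)(C)C)CCCCC)o1
A7 | alternative 3 | 4-hydroxy-4-[(3S)-3-(tert-butyldimethylsilyloxy)octyl]-5-(7-methoxy-7-oxoheptyl)cyclopent-2-en-1-one, hydroxyl trans to the α chain (one ring enantiomer drawn) | COC(=O)CCCCCC[C@H]1C(=O)C=C[C@@]1(O)CC[C@@H](O[Si](C)(C)C(C)(C)C)CCCCC
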